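A flask charged with 1.80 equiv of partner B cannot feed both its partners, since the substrate and partner A together could take 3.50, so partner B is the limiting reagent and the question is how it divides.

| flask | substrate | partner A | partner B | remark | time |
|---|---|---|---|---|---|
| Wednesday's | 2 mM | 2.5 equiv | 0.90 equiv | run made earlier |  |
| Sunday's | 2 mM | 2.5 equiv | 3.6 equiv | run made earlier |  |
| Tuesday's | 2 mM | 1.2 equiv | 1.8 equiv | run made earlier |  |
| flask | 2.0 mM | 2.50 equiv | 1.80 equiv |  | 1.5 h |

- Wednesday's (time / min: product / %, substrate / %): 15.0: 18.2, 80.3; 25.0: 18.4, 81.3; 40.0: 17.9, 80.6; 50.0: 17.2, 80.0
- Sunday's (time / min: product / %, substrate / %): 4.00: 77.5, 14.5; 10.0: 89.6, 5.6; 25.0: 94.6, 1.7; 50.0: 94.1, 0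
- Tuesday's (time / min: product / %, substrate / %): 15.0: 58.6, 25.0; 25.0: 58.6, 24.6; 40.0: 57.7, 25.6; 50.0: 58.1, 25.5

(standard deviation of a reading: 0.5 percentage points)

- the earlier runs were read with a standard deviation of 0.5 percentage points
- steps under discussion: substrate + partner B -> open intermediate; partner B + partner A -> second intermediate; open intermediate + second intermediate -> product; second intermediate -> decomposed reagent
- the reaction counts as stopped when no species that holds the substrate changes by six tenths of a point or more over the second half of the time

* at 1.5 h, what has stopped the reaction, if anything has (the partner B has run out first / all of the substrate has reacted / the partner A has run out first / it is still moving)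
* amount of product at 1.5 h, in percent of the substrate charged

Taken with its main step by itself, substrate + partner B, this flask holds more partner B than substrate, and the substrate would be opened entirely.

The step of partner B with partner A changes that. Both steps are first order in partner B, so its concentration cancels from their ratio, and the fractions of charge left, s of substrate and a of partner A, are tied together whatever the time. In Tuesday's flat readings s averages 25.2%, and the partner B not taken by substrate leaves a at 12.4%, so ln s over ln a is 0.660. This ratio is the selectivity factor S, and s equals a raised to the power S. Wednesday's run, with s at 80.5% and a at 71.8%, reads 0.655.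

In this flask the ledger of partner B makes s plus the partner A left, in equivalents, equal 1.70, and with S that gives s = 58.7% and a = 44.5%, a conversion of 41.3%.

The remaining steps leave that ledger alone. Over the whole run this flask makes 3.36 times as much second intermediate as open intermediate, close to the 3.63 reckoned for Wednesday's run, whose readings show a gap of 1.5 percentage points between conversion and product. The reckoning here therefore gives 39.8% of product.

The forecast, using 0.67 for the factor, says the partner B has run out first and 39.8%: “Everything has stopped well before 1.5 h.”

    substrate + partner B → open intermediate (k = 4.50 L mol⁻¹ s⁻¹)
    partner B + partner A → second intermediate (k = 6.80 L mol⁻¹ s⁻¹)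
    open intermediate + second intermediate → product (k = 7.20 L mol⁻¹ s⁻¹)
    second intermediate → decomposed reagent (k = 0.00310 s⁻¹)

The flask holds 40.7% of product at 1.5 h: the partner B has run out first, with 0% of its charge left, and the substrate already stands at 58.7% at 0.0750 h. With partner A at 45% of its charge, S gives 59.0% of substrate, and the flask holds 58.6%. The neighbour charged with 1.50 equiv of partner A ends with 22% of that charge, for which S gives 36.8% of substrate, and that neighbour holds 36.8%.

The earlier runs and the new flask come from a simulation with constants of no real substance; scatter was added.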